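**Plan**

1. The target is 19(R)-hydroxy-PGF1α. Its one ring (C8–C12) carries a cis-1,3-diol at C9/C11, trans chains at C8/C12 and an (E)-C13=C14–C15(S)-ol. This is the footprint of a C9–O–O–C11 bridged 2,3-dioxabicyclo[2.2.1]heptane, so C8/C9, C11/C12 and C14/C15 can be read as three skipped Z-olefins with bis-allylic C10 and C13.
2. Retrosynthesis: the 9,11-diol goes back to the peroxide bridge (a temporary ring). One cyclooxygenase event then cuts C8–C12, C9–O, C11–O and C15–O and leaves acyclic (8Z,11Z,14Z,19R)-19-hydroxyicosa-8,11,14-trienoic acid.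
3. This acid is cut at C9–C10 and C13–C14 (alkyne–propargyl halide couplings, then threefold cis-semihydrogenation) into a C1–C9 alkynoate, a C4 butynyl linchpin and a C14–C20 (R)-alkynol.
4. Forward: C1–C9 + C10–C13, then + C14–C20, triyne to Z,Z,Z-triene, ester to acid. In the key step the dioxolane closes first and the cyclopentane last, and the peroxide bridge is reduced off in the same pot.
5. Stereochemistry: C19 comes from (R)-propylene oxide (chiral pool), the olefin geometry from syn-hydrogenation, and C8, C9, C11, C12, C15 and the 13E olefin from the enzyme-controlled key step.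

Key step: step 9

Assumption: the (ω-1)-hydroxyl of the trienoic acid substrate is taken to be tolerated in the hydrophobic ω-groove of the cyclooxygenase channel, as ω-hydroxylated C20 polyenoic acids are substrates of this enzyme class, at a rate expected to be lower than for the parent acid.

**Route**

Step 1
Reactants: 1 (R)-2-methyloxirane [(R)-propylene oxide]; 2 (4-bromobut-1-yn-1-yl)trimethylsilane
Product: 4 (2R)-7-(trimethylsilyl)hept-6-yn-2-ol, via Grignard reagent 3 (not isolated)
Conditions: 2, Mg, THF, 40 °C; then CuI (10 mol%), 1, −30 → 0 °C; aq. NH4Cl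
Reagents that add atoms: none
Why: Copper(I)-catalysed SN2 ring opening of the terminal epoxide by the primary Grignard reagent should occur at the unsubstituted carbon, so the C–O bond of the stereocentre is not touched and (R)-propylene oxide hands its configuration to the future C19 carbinol (chiral-pool transfer).

Step 2
Reactants: 4 (2R)-7-(trimethylsilyl)hept-6-yn-2-ol
Product: 5 (2R)-hept-6-yn-2-ol
Conditions: K2CO3 (cat.), MeOH, rt
Reagents that add atoms: none
Why: Base-catalysed methanolysis of the C(sp)–Si bond (protodesilylation of an alkynylsilane) should free the terminal alkyne without affecting the secondary alcohol or its configuration.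

Step 3
Reactants: 6 non-8-ynoic acid
Product: 7 methyl non-8-ynoate
Conditions: MeOH, H2SO4 (cat.), reflux
Reagents that add atoms: methanol, CO
Why: Fischer esterification masks the acid as the methyl ester so that the carboxylate does not interfere with the copper acetylide chemistry that follows.

Step 4
Reactants: 7 methyl non-8-ynoate; 8 4-chlorobut-2-yn-1-ol
Product: 10 methyl 13-hydroxytrideca-8,11-diynoate, via 4-iodobut-2-yn-1-ol 9 (not isolated)
Conditions: CuI (1 equiv), NaI, Cs2CO3, DMF, rt, Ar
Reagents that add atoms: none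
Why: Copper(I)-mediated alkyne–propargyl halide coupling (Finkelstein exchange to the iodide, then SN2 displacement by the copper acetylide) should form the C9–C10 bond of the skipped diyne under carbonate conditions that leave the ester and the free primary alcohol alone.

Step 5
Reactants: 10 methyl 13-hydroxytrideca-8,11-diynoate
Product: 11 methyl 13-bromotrideca-8,11-diynoate
Conditions: CBr4, PPh3, CH2Cl2, −20 → 0 °C
Reagents that add atoms: carbon tetrabromide, BrC(Br)(Br)Br
Why: The Appel reaction should convert the primary propargylic alcohol into the bromide under neutral conditions that do not isomerise the base-sensitive 1,4-diyne.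

Step 6
Reactants: 11 methyl 13-bromotrideca-8,11-diynoate; 5 (2R)-hept-6-yn-2-ol
Product: 13 methyl (19R)-19-hydroxyicosa-8,11,14-triynoate, via propargylic iodide 12 (not isolated)
Conditions: CuI (1 equiv), NaI, Cs2CO3, DMF, rt, Ar, dark
Reagents that add atoms: none
Why: The same copper(I)-mediated alkyne–propargyl halide coupling should form the C13–C14 bond, since the secondary alcohol of 5 is not alkylated by carbonate in the presence of the far more nucleophilic copper acetylide and the remote stereocentre is not involved.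

Step 7
Reactants: 13 methyl (19R)-19-hydroxyicosa-8,11,14-triynoate
Product: 14 methyl (8Z,11Z,14Z,19R)-19-hydroxyicosa-8,11,14-trienoate
Conditions: H2 (1 atm), P-2 Ni [Ni(OAc)2·4H2O, NaBH4], ethylenediamine, EtOH, rt, stopped at 3 equiv H2
Reagents that add atoms: none
Why: Catalytic semihydrogenation on ethylenediamine-poisoned nickel boride adds H2 syn to each alkyne and releases the cis-olefin faster than it reduces it further, so the triyne should give the all-Z skipped triene with the ester and carbinol untouched.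

Step 8
Reactants: 14 methyl (8Z,11Z,14Z,19R)-19-hydroxyicosa-8,11,14-trienoate
Product: 15 (8Z,11Z,14Z,19R)-19-hydroxyicosa-8,11,14-trienoic acid
Conditions: LiOH, THF/H2O (degassed), rt, Ar; then dil. HCl to pH 4
Reagents that add atoms: lithium hydroxide, [Li+].[OH-]
Why: Mild saponification (acyl–oxygen cleavage by hydroxide) should free the carboxylate that the enzyme needs as its anchor, and a skipped triene does not conjugate under these conditions at room temperature.

Step 9
Reactants: 15 (8Z,11Z,14Z,19R)-19-hydroxyicosa-8,11,14-trienoic acid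
Product: 18 7-[(1R,2R,3R,5S)-2-[(1E,3S,7R)-3,7-dihydroxyoct-1-en-1-yl]-3,5-dihydroxycyclopentyl]heptanoic acid [19(R)-hydroxy-PGF1α], via 19-hydroxy-PGG1 16 (not isolated), via 19-hydroxy-PGH1 17 (not isolated)
Conditions: purified ovine cyclooxygenase-1 (prostaglandin-endoperoxide H synthase), hematin, hydroquinone, O2-saturated 0.1 M Tris-HCl pH 8.0, 25 °C, short incubation; then SnCl2, EtOH, 0 °C → rt; pH 3–4, EtOAc, RP-HPLC
Reagents that add atoms: dioxygen, O=O
Why: Cyclooxygenase (a haem-dependent fatty-acid bis-dioxygenase with a peroxidase site) removes the pro-S hydrogen of bis-allylic C13 with its tyrosyl radical; the C11–C15 pentadienyl radical takes up O2 at C11, the 11-peroxyl radical adds to C9 of the C8=C9 olefin (5-exo-trig, closing the 1,2-dioxolane), the C8 radical adds to C12 of the 12,14-diene (5-exo-trig, closing the carbocycle C8–C12 as the last ring) and the C13–C15 allyl radical takes up a second O2 at C15 to give 16, whose hydroperoxide is reduced at the peroxidase site (hydroquinone as electron donor) to 17 before SnCl2 cleaves the O–O bridge to the 9,11-diol. The closest known reaction type is the native conversion of (8Z,11Z,14Z)-icosatrienoic acid into the PGH1 endoperoxide and its stannous chloride reduction to PGF1α, and ω-hydroxylated C20 polyenoic acids are accepted by the same enzyme class. C11 (R) is set by O2 entering anti to the abstracted hydrogen, C9 (S) by the two-atom peroxide tether, which can span only one face of the forming ring (hence the cis-diol), C8 (R) and C12 (R) by the enzyme-held L-shaped chain conformation that forces the trans arrangement of the two chains, which the uncatalysed radical cyclisation does not give, and C15 (S) by the direction of O2 access to the allyl radical, whose transoid form fixes 13E. The step needs regioselectivity for abstraction of H-13 over H-10 and for the complete cascade over release of simple 11- or 15-hydroperoxides; both are secured by the C1 carboxylate anchor at the channel mouth, which places C13 under the tyrosyl radical, and by the Z,Z,Z geometry of the C8–C15 triene, while the C19 carbinol lies in the ω-groove away from every reacting atom and is carried through unchanged.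

**Compound list**

1 | (R)-2-methyloxirane [(R)-propylene oxide] | C[C@@H]1CO1 | starting material
2 | (4-bromobut-1-yn-1-yl)trimethylsilane | C[Si](C)(C)C#CCCBr | starting material
3 | [4-(trimethylsilyl)but-3-yn-1-yl]magnesium bromide | C[Si](C)(C)C#CCC[Mg]Br | intermediate
4 | (2R)-7-(trimethylsilyl)hept-6-yn-2-ol | C[C@@H](O)CCCC#C[Si](C)(C)C | intermediate
5 | (2R)-hept-6-yn-2-ol | C[C@@H](O)CCCC#C | intermediate
6 | non-8-ynoic acid | C#CCCCCCCC(=O)O | starting material
7 | methyl non-8-ynoate | C#CCCCCCCC(=O)OC | intermediate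
8 | 4-chlorobut-2-yn-1-ol | OCC#CCCl | starting material
9 | 4-iodobut-2-yn-1-ol | OCC#CCI | intermediate
10 | methyl 13-hydroxytrideca-8,11-diynoate | COC(=O)CCCCCCC#CCC#CCO | intermediate
11 | methyl 13-bromotrideca-8,11-diynoate | COC(=O)CCCCCCC#CCC#CCBr | intermediate
12 | methyl 13-iodotrideca-8,11-diynoate | COC(=O)CCCCCCC#CCC#CCI | intermediate
13 | methyl (19R)-19-hydroxyicosa-8,11,14-triynoate | C[C@@H](O)CCCC#CCC#CCC#CCCCCCCC(=O)OC | intermediate
14 | methyl (8Z,11Z,14Z,19R)-19-hydroxyicosa-8,11,14-trienoate | C[C@@H](O)CCC/C=C\C/C=C\C/C=C\CCCCCCC(=O)OC | intermediate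
15 | (8Z,11Z,14Z,19R)-19-hydroxyicosa-8,11,14-trienoic acid | C[C@@H](O)CCC/C=C\C/C=C\C/C=C\CCCCCCC(=O)O | intermediate
16 | 7-[(1R,4S,5R,6R)-6-[(1E,3S,7R)-3-hydroperoxy-7-hydroxyoct-1-en-1-yl]-2,3-dioxabicyclo[2.2.1]heptan-5-yl]heptanoic acid [19(R)-hydroxy-PGG1] | C[C@@H](O)CCC[C@H](OO)/C=C/[C@@H]1[C@@H](CCCCCCC(=O)O)[C@@H]2C[C@H]1OO2 | intermediate
17 | 7-[(1R,4S,5R,6R)-6-[(1E,3S,7R)-3,7-dihydroxyoct-1-en-1-yl]-2,3-dioxabicyclo[2.2.1]heptan-5-yl]heptanoic acid [19(R)-hydroxy-PGH1] | C[C@@H](O)CCC[C@H](O)/C=C/[C@@H]1[C@@H](CCCCCCC(=O)O)[C@@H]2C[C@H]1OO2 | intermediate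
18 | 7-[(1R,2R,3R,5S)-2-[(1E,3S,7R)-3,7-dihydroxyoct-1-en-1-yl]-3,5-dihydroxycyclopentyl]heptanoic acid [19(R)-hydroxy-PGF1α] | C[C@@H](O)CCC[C@H](O)/C=C/[C@@H]1[C@@H](CCCCCCC(=O)O)[C@@H](O)C[C@H]1O | target

**Count and risks**

Total step count: 9. Longest linear sequence: 7 steps (steps 3–9, from non-8-ynoic acid).

Steps most likely to fail:

1. Step 9. The (ω-1)-hydroxylated acid may be turned over slowly or abortively: release after the first oxygen insertion gives simple 11- or 15-hydroperoxy acids, the enzyme may inactivate itself before conversion is complete, and the endoperoxide may isomerise to keto-alcohols before the stannous chloride reaches it. The fallback takes the ring from the chiral pool instead of closing it; it sets out from 5 and comes back at 18.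
   - ω-Chain reagent: silylation of 5 (TBSCl, imidazole) should give tert-butyl[(2R)-hept-6-yn-2-yloxy]dimethylsilane F1. Lithiation (n-BuLi) and diethyl chlorophosphate should give diethyl [(6R)-6-(tert-butyldimethylsilyloxy)hept-1-yn-1-yl]phosphonate F2. Pd(II)-catalysed hydration of the alkynylphosphonate should give diethyl [(6R)-6-(tert-butyldimethylsilyloxy)-2-oxoheptyl]phosphonate F3.
   - Attachment and C15: Horner–Wadsworth–Emmons olefination (LiCl, i-Pr2NEt, MeCN) with commercial (3aR,4R,5R,6aS)-4-formyl-2-oxohexahydro-2H-cyclopenta[b]furan-5-yl benzoate (O=C[C@@H]1[C@H]2CC(=O)O[C@H]2C[C@H]1OC(=O)c1ccccc1) should give the E-enone benzoate F4. CBS reduction with the (R)-oxazaborolidine and catecholborane should give the 15S-allylic alcohol benzoate F5.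
   - Protecting groups: K2CO3/MeOH should remove the benzoate to give the 11,15-diol lactone F6, and TBSCl/imidazole should give the 11,15,19-tris(silyl ether) lactone F7.
   - α-Chain: DIBAL-H at −78 °C should give the lactol F8. Wittig reaction with the ylide from (4-carboxybutyl)triphenylphosphonium bromide (KOt-Bu, THF) should give the 11,15,19-tris-O-TBS-19-hydroxy-PGF2α acid F9.
   - Finish: hydrogenation over Pd/C at low temperature should reduce the cis-5,6 olefin selectively, the 13,14 olefin being shielded by the flanking 11- and 15-silyl ethers, to give the 11,15,19-tris-O-TBS-19-hydroxy-PGF1α acid F10. Aqueous HF in MeCN should then give 18.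

2. Step 7. The threefold semihydrogenation may run past the triene or stop short of it, and some Z→E isomerisation may occur, giving a mixture that is hard to separate. The fallback makes the olefins by Z-selective Wittig chemistry and never forms the triyne; it sets out from 1 and comes back at 14.
   - Aldehyde: CuI-catalysed opening of 1 with but-3-enylmagnesium bromide should give (2R)-hept-6-en-2-ol F11. Silylation should give tert-butyl[(2R)-hept-6-en-2-yloxy]dimethylsilane F12, and ozonolysis (O3, then PPh3) should give (5R)-5-(tert-butyldimethylsilyloxy)hexanal F13.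
   - Bis-ylide precursor: commercial (Z)-hex-3-ene-1,6-diol should be converted (CBr4, PPh3) into (Z)-1,6-dibromohex-3-ene F14 and then (PPh3, MeCN, reflux) into (Z)-hex-3-ene-1,6-diylbis(triphenylphosphonium) dibromide F15.
   - Double Wittig: the bis-ylide (NaHMDS, THF/DMPU, −78 °C) is treated in sequence with commercial methyl 8-oxooctanoate and F13. This should give methyl (8Z,11Z,14Z,19R)-19-(tert-butyldimethylsilyloxy)icosa-8,11,14-trienoate F16, which is separated from the two symmetrical double-Wittig products. HF·pyridine should then give 14.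

3. Step 6. Base-induced propargyl–allenyl isomerisation and oligomerisation of the ester-bearing diynyl bromide may compete during a slow coupling with the hydroxy-alkyne, and the triyne may autoxidise on isolation. The fallback inverts the order of assembly so that C9–C10 is formed last and the labile bromide meets the robust alkyne 7, which can be used in excess; it sets out from 5 and comes back at 13.
   - Coupling of 5 with excess 8 (CuI, NaI, Cs2CO3, DMF, via 9) should give (10R)-undeca-2,5-diyne-1,10-diol F17.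
   - Appel bromination at −30 °C, selective for the primary propargylic hydroxyl, should give (2R)-11-bromoundeca-6,9-diyn-2-ol F18.
   - Coupling of F18 with excess 7 (CuI, Cs2CO3, DMF, no iodide additive) should give 13.

**Further compounds**

F1 | step 9 | tert-butyl[(2R)-hept-6-yn-2-yloxy]dimethylsilane | C[C@@H](O[Si](C)(C)C(C)(C)C)CCCC#C
F2 | step 9 | diethyl [(6R)-6-(tert-butyldimethylsilyloxy)hept-1-yn-1-yl]phosphonate | C[C@@H](O[Si](C)(C)C(C)(C)C)CCCC#CP(=O)(OCC)OCC
F3 | step 9 | diethyl [(6R)-6-(tert-butyldimethylsilyloxy)-2-oxoheptyl]phosphonate | C[C@@H](O[Si](C)(C)C(C)(C)C)CCCC(=O)CP(=O)(OCC)OCC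
F4 | step 9 | (3aR,4R,5R,6aS)-4-[(1E,7R)-7-(tert-butyldimethylsilyloxy)-3-oxooct-1-en-1-yl]-2-oxohexahydro-2H-cyclopenta[b]furan-5-yl benzoate | C[C@@H](O[Si](C)(C)C(C)(C)C)CCCC(=O)/C=C/[C@@H]1[C@H]2CC(=O)O[C@H]2C[C@H]1OC(=O)c1ccccc1
F5 | step 9 | (3aR,4R,5R,6aS)-4-[(1E,3S,7R)-7-(tert-butyldimethylsilyloxy)-3-hydroxyoct-1-en-1-yl]-2-oxohexahydro-2H-cyclopenta[b]furan-5-yl benzoate | C[C@@H](O[Si](C)(C)C(C)(C)C)CCC[C@H](O)/C=C/[C@@H]1[C@H]2CC(=O)O[C@H]2C[C@H]1OC(=O)c1ccccc1
F6 | step 9 | (3aR,4R,5R,6aS)-4-[(1E,3S,7R)-7-(tert-butyldimethylsilyloxy)-3-hydroxyoct-1-en-1-yl]-5-hydroxyhexahydro-2H-cyclopenta[b]furan-2-one | C[C@@H](O[Si](C)(C)C(C)(C)C)CCC[C@H](O)/C=C/[C@@H]1[C@H]2CC(=O)O[C@H]2C[C@H]1O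
F7 | step 9 | (3aR,4R,5R,6aS)-4-[(1E,3S,7R)-3,7-bis(tert-butyldimethylsilyloxy)oct-1-en-1-yl]-5-(tert-butyldimethylsilyloxy)hexahydro-2H-cyclopenta[b]furan-2-one | C[C@@H](O[Si](C)(C)C(C)(C)C)CCC[C@H](O[Si](C)(C)C(C)(C)C)/C=C/[C@@H]1[C@H]2CC(=O)O[C@H]2C[C@H]1O[Si](C)(C)C(C)(C)C
F8 | step 9 | (3aR,4R,5R,6aS)-4-[(1E,3S,7R)-3,7-bis(tert-butyldimethylsilyloxy)oct-1-en-1-yl]-5-(tert-butyldimethylsilyloxy)hexahydro-2H-cyclopenta[b]furan-2-ol (lactol, anomeric mixture) | C[C@@H](O[Si](C)(C)C(C)(C)C)CCC[C@H](O[Si](C)(C)C(C)(C)C)/C=C/[C@@H]1[C@H]2CC(O)O[C@H]2C[C@H]1O[Si](C)(C)C(C)(C)C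
F9 | step 9 | (5Z)-7-[(1R,2R,3R,5S)-2-[(1E,3S,7R)-3,7-bis(tert-butyldimethylsilyloxy)oct-1-en-1-yl]-3-(tert-butyldimethylsilyloxy)-5-hydroxycyclopentyl]hept-5-enoic acid | C[C@@H](O[Si](C)(C)C(C)(C)C)CCC[C@H](O[Si](C)(C)C(C)(C)C)/C=C/[C@@H]1[C@@H](C/C=C\CCCC(=O)O)[C@@H](O)C[C@H]1O[Si](C)(C)C(C)(C)C
F10 | step 9 | 7-[(1R,2R,3R,5S)-2-[(1E,3S,7R)-3,7-bis(tert-butyldimethylsilyloxy)oct-1-en-1-yl]-3-(tert-butyldimethylsilyloxy)-5-hydroxycyclopentyl]heptanoic acid | C[C@@H](O[Si](C)(C)C(C)(C)C)CCC[C@H](O[Si](C)(C)C(C)(C)C)/C=C/[C@@H]1[C@@H](CCCCCCC(=O)O)[C@@H](O)C[C@H]1O[Si](C)(C)C(C)(C)C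
F11 | step 7 | (2R)-hept-6-en-2-ol | C[C@@H](O)CCCC=C
F12 | step 7 | tert-butyl[(2R)-hept-6-en-2-yloxy]dimethylsilane | C[C@@H](O[Si](C)(C)C(C)(C)C)CCCC=C
F13 | step 7 | (5R)-5-(tert-butyldimethylsilyloxy)hexanal | C[C@@H](O[Si](C)(C)C(C)(C)C)CCCC=O
F14 | step 7 | (Z)-1,6-dibromohex-3-ene | BrCC/C=C\CCBr
F15 | step 7 | (Z)-hex-3-ene-1,6-diylbis(triphenylphosphonium) dibromide | [Br-].[Br-].c1ccccc1[P+](c1ccccc1)(c1ccccc1)CC/C=C\CC[P+](c1ccccc1)(c1ccccc1)c1ccccc1
F16 | step 7 | methyl (8Z,11Z,14Z,19R)-19-(tert-butyldimethylsilyloxy)icosa-8,11,14-trienoate | C[C@@H](O[Si](C)(C)C(C)(C)C)CCC/C=C\C/C=C\C/C=C\CCCCCCC(=O)OC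
F17 | step 6 | (10R)-undeca-2,5-diyne-1,10-diol | C[C@@H](O)CCCC#CCC#CCO
F18 | step 6 | (2R)-11-bromoundeca-6,9-diyn-2-ol | C[C@@H](O)CCCC#CCC#CCBr
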